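The data are simulated for substances that don't exist.

all flasks: solid electrophile 0.050 M
- winter: nucleophile 0.045 M; free base 0.014 M; run made earlier
- spring: nucleophile 0.045 M; free base 0.021 M; run made earlier
- dusk: nucleophile 0.045 M; free base 0.024 M; run made earlier
- Thursday's: nucleophile 0.0450 M; free base 0.0190 M; time 3.0 d
- Tuesday's: nucleophile 0.0450 M; free base 0.0250 M; time 3.0 d
- Monday's: nucleophile 0.0450 M; free base 0.0150 M; time 3.0 d

| run | time / h | solid electrophile / % | product / % |
|---|---|---|---|
| winter | 10.0 | 77.3 | 18.3 |
| winter | 20.0 | 58.4 | 37.7 |
| winter | 25.0 | 48.0 | 45.6 |
| winter | 40.0 | 24.8 | 58.3 |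
| spring | 3.00 | 94.1 | 2.7 |
| spring | 6.00 | 85.2 | 8.3 |
| spring | 15.0 | 67.8 | 25.6 |
| spring | 40.0 | 24.4 | 62.3 |
| dusk | 3.00 | 92.5 | 4.4 |
| dusk | 6.00 | 87.0 | 7.8 |
| dusk | 15.0 | 66.1 | 28.1 |
| dusk | 40.0 | 22.4 | 67.1 |

(scatter of a reading: 1 percentage point)
- at the start none of the solid electrophile is in solution
- what has only dissolved of solid electrophile counts as not reacted
- part of the solid electrophile that has reacted (what has only dissolved counts as not reacted) at the end, Thursday's
- part of the solid electrophile that has reacted (what has only dissolved counts as not reacted) at the end, Tuesday's
- part of the solid electrophile that has reacted (what has only dissolved counts as not reacted) at the end, Monday's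
- what raising the concentration of free base from its lowest to its highest value here does to the part of the solid electrophile that has reacted (what has only dissolved counts as not reacted) (changes below 5 percentage points count as none) (no change / it rises / it falls)

If you follow the product peak, it soon passes what the free base could take up. Winter reads 58.3 % at 40.0 h, more than its free base, which is worth 28.0 % of the charge. So suppose each product sets one acid free. Free base takes that acid first, then nucleophile, the limiting reagent at 0.900 equivalents, and bound nucleophile makes no product. Monday's gives 60.0 % for what I call the acid budget: nucleophile plus free base over twice the solid electrophile. It means the fraction of the charge that can react while every acid is bound.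

Thursday's budget is 64.0 % and Tuesday's 70.0 %, a step of 10 percentage points from Monday's, more than the margin. So I say it rises.

Is one number enough? Winter's solid still reads 24.8 % at 40.0 h, so time may matter too. Winter's budget is 59.0 %, and its product was still climbing from 45.6 % at 25.0 h. The readings show no stop, so I expect each flask on its budget or somewhat above.

The forecast has the same values, 64 %, 70 % and 60 %, and also says it rises. But it calls them a ceiling and sees that “winter is visibly stalling”.

The flask gives 69.8 %, 74.5 % and 66.5 %, and it rises by 8 points. Each stands above its budget .

    electrophile + nucleophile → acid set free + product (k = 0.243 L mol⁻¹ min⁻¹)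
    nucleophile + acid set free ⇌ protonated nucleophile, settled at all times (K = 5370 L mol⁻¹)
    acid set free + free base ⇌ salt of the base, settled at all times (K = 2.71 × 10⁶ L mol⁻¹)
    solid electrophile ⇌ electrophile, rate k4*(cs4 - [electrophile]) while solid is left; crystals form when [electrophile] > cs4 (solubility = 17.0 mM, k = 0.00116 min⁻¹)

Monday's ends holding acid set free worth 13.7 % of the charge, unbound, where the budget has none. Now cut Monday's nucleophile to 0.018 M. That neighbour's budget is 33.0 %, and it gives 34.9 % at 3.00 d, with 65 % of its charged solid electrophile still there, solid or dissolved.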